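Start from 2.00, the charge ratio of epsilon, meaning Z charged per E charged. J holds two Z per E, so call spare Z the amount [Z]₀ − 2[E]₀. Below the mark, Z is the limiting reagent; above it, Z has a way to go past J.

| flask | E | Z | remark | time |
|---|---|---|---|---|
| oak | 0.021 M | 0.12 M | run made earlier |  |
| alder | 0.064 M | 0.12 M | run made earlier |  |
| cedar | 0.10 M | 0.094 M | run made earlier |  |
| eta | 0.10 M | 0.0600 M |  | 30 min |
| gamma | 0.030 M | 0.120 M |  | 30 min |
| epsilon | 0.030 M | 0.0600 M |  | 30 min |
| beta | 0.10 M | 0.120 M |  | 30 min |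

| oak: time / min | oak: J / % | alder: time / min | alder: J / % | cedar: time / min | cedar: J / % |
|---|---|---|---|---|---|
| 4.00 | 34.6 | 4.00 | 48.1 | 1.50 | 18.2 |
| 8.00 | 24.8 | 8.00 | 58.5 | 3.00 | 21.1 |
| 12.0 | 23.8 | 12.0 | 65.6 | 6.00 | 20.3 |
| 15.0 | 24.9 | 15.0 | 68.7 | 12.0 | 22.0 |
| 20.0 | 27.4 | 20.0 | 72.3 | 20.0 | 24.1 |

(each reading ± 0.5 percentage points)

* all flasks from highest to lowest amount of J, in percent of the E charged, at 30 min (eta / gamma / epsilon / beta)
* the amount of J, in percent of the E charged of the flask you put first, at 30 min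
* the amount of J, in percent of the E charged of the flask you put last, at 30 min

- the numbers in the tables scatter with a standard deviation of 0.5 percentage points

Read the runs by this ratio. Oak, at 5.71, reads 34.6% at 4.00 min, dips to 23.8% at 12.0 min and is climbing slowly at the end. Alder, at 1.88, rises to 72.3% by 20.0 min. Cedar, at 0.940, stalls near 24.1%.

So when you take over, expect epsilon, at 2.00, near alder's last reading, and expect eta, at ratio 0.600, lower than cedar. Hold the E charge of epsilon as written: oak and alder share their Z, and at 20.0 min oak, with less E, reads less J than alder.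

The forecast gives epsilon > beta > gamma > eta, with 66% and 14%, and warns: “Beta versus gamma is close.”

The flasks give epsilon > gamma > beta > eta, with 70.4% and 10.4%. They part from the forecast on one point: gamma, at 47.2%, stands above beta, at 37.8%.

    Z + J ⇌ G + Q (K = 3.90, k = 0.110 M⁻¹ s⁻¹)
    E + Z → X + Q (k = 0.340 M⁻¹ s⁻¹)
    Z → L (k = 4.10 × 10⁻⁴ s⁻¹)
    Z + X → J + Q (k = 0.230 M⁻¹ s⁻¹)

Now put the ratio to the neighbour flask, which is epsilon with 0.10 M of Z. Its ratio is 3.33, above epsilon's 2.00, so its spare Z comes to 0.0400 M. At 30.0 min it holds E 0% and X 0.0520%, and the spare Z is found in three places: G at 41.3% of the E charged, free Z at 12% of its own charge, and L at 0.0155 M. Together these make 0.0400 M. J in the neighbour flask reads 58.6%, against 70.4% in epsilon.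

(The numbers in the tables are simulated on assumed constants.)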